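At the last readings of both earlier runs the right-handed substrate stands higher than the left-handed substrate while left-handed product P has accumulated, as in a kinetic resolution of a racemate by a single-handed catalyst.

in all of them: left-handed substrate 20 mM; right-handed substrate 20 mM; free catalyst 10 µM
- autumn: coupling partner 28 mM; run made earlier
- midnight: coupling partner 44 mM; run made earlier
- flask: coupling partner 20.0 mM; time 50 min

- autumn (time / min: right-handed substrate / %, left-handed substrate / %, left-handed product / %): 6.00: 48.6, 49.4, 1.2; 12.0: 49.4, 47.9, 3.1; 20.0: 48.2, 45.8, 3.8; 25.0: 49.6, 45.3, 4.4; 30.0: 47.5, 44.5, 6.0; 40.0: 47.2, 43.2, 8.0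
- midnight (time / min: right-handed substrate / %, left-handed substrate / %, left-handed product / %): 2.50: 49.3, 48.7, 2.1; 8.00: 48.7, 47.4, 2.2; 15.0: 48.8, 45.9, 5.2; 20.0: 48.8, 43.7, 6.4; 30.0: 46.0, 41.9, 9.0; 40.0: 46.1, 40.5, 11.3

(standard deviation of a reading: 0.5 percentage points)

* whether the excess of right-handed substrate over left-handed substrate among what is left of the two reaches 99 % by 50 min (yes / no)
* the highest excess of right-handed substrate over left-handed substrate among what is left of the two up to 50 min

Let e be the excess: right-handed substrate minus left-handed substrate, over their sum. At the last readings, e/P is 0.553 in the autumn run and 0.572 in the midnight run. Their mean, g = 0.563, is the excess gained per unit of product, with P as a fraction of both substrates charged.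

Two chemists dispute the flask. The first counts charges: 20.0 mM of coupling partner can take up the whole 20 mM of left-handed substrate, so the end state of that count is pure right-handed substrate, and 99 % lies within reach.

The second made the forecast and reckons by rate: no, with a top of 4 %, because “Excess tracks conversion”. At the measured g, an excess of 99 % asks for P = 176 %, more than the whole charge, although g is read at low conversion.

My own reckoning sides with the second. The autumn run made 8.0 % in 40.0 min; scaled in proportion to partner and time, this gives an estimate of 7.14 % for the flask, and g turns this into an estimated excess of 4.02 %.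

The simulation gives no and a top of 3.02 %, so the forecast holds.

    free catalyst + left-handed substrate ⇌ catalyst intermediate A (K = 16.0 M⁻¹, k = 490 M⁻¹ s⁻¹)
    free catalyst + right-handed substrate ⇌ catalyst intermediate B (K = 150 M⁻¹, k = 4300 M⁻¹ s⁻¹)
    coupling partner + catalyst intermediate A → free catalyst + left-handed product (k = 83.0 M⁻¹ s⁻¹)
    coupling partner + catalyst intermediate B → free catalyst + right-handed product (k = 2.50 M⁻¹ s⁻¹)
    left-handed substrate ⇌ right-handed substrate (k = 1.40 × 10⁻⁴ s⁻¹)
    free catalyst ⇌ dormant form (K = 5.70, k = 7.60 × 10⁻⁴ s⁻¹)

In the flask, coupling of partner with catalyst intermediate A reached the midpoint of its turnover up to 50.0 min by 20.8 min, while catalyst intermediate B, the resting state, was the largest catalyst form, going from 66.1 % of the catalyst charged at 5.00 min to 44.7 % at 50.0 min. Dormant form rose from 5.08 % to 35.2 % over the same times. The first chemist's count holds as a ledger: by 50.0 min the flask had lost 3.24 mM of partner and made 3.24 mM of left-handed and right-handed product together. With the flask's 6.21 % of P at 50.0 min, g gives 3.50 % against 3.02 %; in the same flask with 50 mM of partner, 13.8 % of P gives 7.77 % against 7.12 %.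

(The readings come from a simulation for an exercise; noise was put on by code.)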